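**Strategy.** Ring B of the decalin (C5–C6–C7=C8–C9–C10, drimane numbering) is cut into a four-carbon unit C10–C5–C6–C7 carried by ring A and a two-carbon unit C8–C9 carried by the side chain. The key step exploits the trisubstituted C7=C8 olefin next to the quaternary C10. An iron-hydride radical–polar crossover annulation joins aldehyde 5 (ring A olefin plus C7 aldehyde) with vinyl tetrazolyl sulfone 9. It forms the C9–C10 bond by Giese addition and the C7=C8 double bond by intramolecular Julia–Kocienski olefination in one operation. The 1,2-dioxane is then closed by stereospecific peroxymercuration of a Z-olefin.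

Key step: step 5

Remark: 2,4,4-trimethylcyclohex-2-en-1-one (1) and 5-(ethylsulfonyl)-1-phenyl-1H-tetrazole (6) are taken as catalogue compounds. Abbreviations: Dec = (1R,4aR,8aR)-2,5,5,8a-tetramethyl-1,4,4a,5,6,7,8,8a-octahydronaphthalen-1-yl; TBS = tert-butyl(dimethyl)silyl; PT = 1-phenyl-1H-tetrazol-5-yl. Dioxane atoms are numbered O1, O2, C3–C6.

Step 1
Reactants: 1 2,4,4-trimethylcyclohex-2-en-1-one
Product: 2 (1S)-2,4,4-trimethylcyclohex-2-en-1-ol
Conditions: (R)-2-methyl-CBS-oxazaborolidine (0.1 equiv), catecholborane, toluene, −78 °C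
Reagents that add atoms: none
Why: Corey–Bakshi–Shibata reduction, in which the oxazaborolidine binds the ketone with the methyl-substituted olefinic carbon as the large group and delivers hydride to one carbonyl face, which should set the (1S)-carbinol.

Step 2
Reactants: 2 (1S)-2,4,4-trimethylcyclohex-2-en-1-ol
Product: 4 ethyl 2-[(1R)-2,6,6-trimethylcyclohex-2-en-1-yl]acetate, via ketene acetal 3 (not isolated)
Conditions: MeC(OEt)3, EtCO2H (cat.), 140 °C, ethanol distilled off
Reagents that add atoms: triethyl orthoacetate CC(OCC)(OCC)OCC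
Why: Johnson–Claisen rearrangement, in which the suprafacial [3,3] shift of ketene acetal 3 transfers the C–O chirality to the new C–C bond at the olefin terminus next to the gem-dimethyl carbon (the later C5) and moves the double bond to C1=C10.

Step 3
Reactants: 4 ethyl 2-[(1R)-2,6,6-trimethylcyclohex-2-en-1-yl]acetate
Product: 5 2-[(1R)-2,6,6-trimethylcyclohex-2-en-1-yl]acetaldehyde
Conditions: i-Bu2AlH (1.05 equiv), CH2Cl2, −78 °C
Reagents that add atoms: none
Why: Half-reduction of the ester through the stable tetrahedral aluminate (i-Bu2AlH reduction) should give the aldehyde without touching the stereocentre or the ring olefin.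

Step 4
Reactants: 6 5-(ethylsulfonyl)-1-phenyl-1H-tetrazole; 7 3-(TBS-oxy)propanal
Product: 9 5-{[(2E)-5-(TBS-oxy)pent-2-en-2-yl]sulfonyl}-1-phenyl-1H-tetrazole, via phosphonate 8 (not isolated)
Conditions: LiN(SiMe3)2 (2.2 equiv), ClP(O)(OEt)2 (1.1 equiv), THF, −78 °C; then 7, −78 to 0 °C
Reagents that add atoms: none
Why: One-pot phosphorylation of the sulfonyl carbanion followed by Horner–Wadsworth–Emmons olefination, in which phosphate elimination should outrun Smiles rearrangement and give the vinyl sulfone (mainly E; the geometry is lost in step 5).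

Step 5
Reactants: 5 2-[(1R)-2,6,6-trimethylcyclohex-2-en-1-yl]acetaldehyde; 9 5-{[(2E)-5-(TBS-oxy)pent-2-en-2-yl]sulfonyl}-1-phenyl-1H-tetrazole
Product: 11 tert-butyl(dimethyl)[2-(Dec)ethoxy]silane, via alkoxide 10 (not isolated)
Conditions: 5 (1.5 equiv), Fe(acac)3 (0.3 equiv), PhSiH2(Oi-Pr) (2.5 equiv), THF, 0 to 23 °C
Reagents that add atoms: none
Why: Proposed new method: an iron hydride made from Fe(acac)3 and the silane transfers a hydrogen atom to the olefinic CH (C1) of ring A in 5 (Mukaiyama-type hydrogen atom transfer), the tertiary C10 radical adds to the β-carbon C9 of 9 (Giese addition), divalent iron reduces the α-sulfonyl radical to the C8 carbanion (radical–polar crossover), and this carbanion closes ring B by 6-exo-trig addition to the C7 aldehyde to give alkoxide 10, which undergoes Smiles rearrangement and loses SO2 and the tetrazololate to leave the C7=C8 double bond (Julia–Kocienski olefination). The closest known reactions are the hydrogen-atom-transfer-initiated Giese/aldol annulation of alkenyl aldehydes with enones, the iron-hydride reductive coupling of olefins with vinyl sulfones, and the intramolecular Julia–Kocienski olefination; only their combination is new. C10 is set in the Giese step by approach of 9 trans to the C5 side chain (the other face is blocked by the axial C4 methyl), which gives the trans ring fusion; C9 is set in the same step, where the staggered transition state should place the C9 hydrogen toward the C5 side chain, the sulfonyl-bearing C8 anti to C5 and the silyloxyethyl chain anti to the C10 methyl, that is the 9R,10R relationship with the chain equatorial. The step needs hydrogen atom transfer to the electron-rich ring olefin only (the electron-poor vinyl sulfone is not an acceptor for it), radical attack at the less substituted carbon C9, and ring closure faster than protonation, which the aprotic medium and the six-membered transition state should secure. The C7/C8 epimers of 10 should converge because the carbanion addition is reversible and only the trans-diaxial adduct eliminates, and both olefin isomers of 9 give the same radical.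

Step 6
Reactants: 11 tert-butyl(dimethyl)[2-(Dec)ethoxy]silane
Product: 12 (1R,4aR,8aR)-1-(2-bromoethyl)-2,5,5,8a-tetramethyl-1,4,4a,5,6,7,8,8a-octahydronaphthalene
Conditions: Ph3PBr2 (1.3 equiv), CH2Cl2, 0 to 23 °C
Reagents that add atoms: triphenylphosphine dibromide BrP(Br)(c1ccccc1)(c1ccccc1)c1ccccc1
Why: Direct Appel-type bromination of the silyl ether (alkoxyphosphonium ion, then SN2 by bromide) under non-acidic conditions should leave the trisubstituted olefin and the stereocentres untouched.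

Step 7
Reactants: 13 methyl (2R)-3-hydroxy-2-methylpropanoate
Product: 14 methyl (2R)-3-(TBS-oxy)-2-methylpropanoate
Conditions: TBSCl, imidazole, DMF, 23 °C
Reagents that add atoms: tert-butyl(chloro)dimethylsilane CC(C)(C)[Si](C)(C)Cl
Why: Imidazole-mediated silylation of the primary alcohol, in which the stereocentre is not involved.

Step 8
Reactants: 14 methyl (2R)-3-(TBS-oxy)-2-methylpropanoate
Product: 15 (2R)-3-(TBS-oxy)-2-methylpropanal
Conditions: i-Bu2AlH (1.05 equiv), CH2Cl2, −78 °C; cold work-up, used at once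
Reagents that add atoms: none
Why: Low-temperature i-Bu2AlH half-reduction through the tetrahedral aluminate should give the aldehyde, and cold work-up with immediate use should keep the α-stereocentre.

Step 9
Reactants: 15 (2R)-3-(TBS-oxy)-2-methylpropanal
Product: 16 (2R,3R)-1-(TBS-oxy)-2-methylhex-5-yn-3-ol
Conditions: allenyltributylstannane, BF3·OEt2, CH2Cl2, −78 °C
Reagents that add atoms: allenyltributylstannane C=C=C[Sn](CCCC)(CCCC)CCCC
Why: Lewis-acid-mediated SE2' propargylation through an open transition state that follows the Felkin–Anh model of the α-methyl aldehyde, which should give the 2,3-syn (3R) homopropargylic alcohol.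

Step 10
Reactants: 16 (2R,3R)-1-(TBS-oxy)-2-methylhex-5-yn-3-ol; 12 (1R,4aR,8aR)-1-(2-bromoethyl)-2,5,5,8a-tetramethyl-1,4,4a,5,6,7,8,8a-octahydronaphthalene
Product: 17 (2R,3R)-1-(TBS-oxy)-2-methyl-8-(Dec)oct-5-yn-3-ol
Conditions: n-BuLi (2.1 equiv), THF/DMPU, −78 to −20 °C; then 12, Bu4NI (cat.), −20 to 23 °C
Reagents that add atoms: none
Why: SN2 alkylation of the acetylide carbon of the alkoxide–acetylide dianion with the primary bromide joins the two fragments without affecting any stereocentre.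

Step 11
Reactants: 17 (2R,3R)-1-(TBS-oxy)-2-methyl-8-(Dec)oct-5-yn-3-ol
Product: 18 (2R,3R,5Z)-1-(TBS-oxy)-2,6-dimethyl-8-(Dec)oct-5-en-3-ol
Conditions: MeMgBr (5 equiv), Fe(acac)3 (0.2 equiv), dppe (0.2 equiv), THF, −20 to 0 °C; then aq. NH4Cl
Reagents that add atoms: methylmagnesium bromide C[Mg]Br
Why: Hydroxyl-directed iron-catalysed carbomagnesiation of the homopropargylic alcohol, in which syn addition of methyl (distal carbon) and magnesium (proximal, chelated) followed by protonation should give the Z-trisubstituted olefin with the decalin chain cis to the carbinol arm.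

Step 12
Reactants: 18 (2R,3R,5Z)-1-(TBS-oxy)-2,6-dimethyl-8-(Dec)oct-5-en-3-ol
Product: 19 (2R,3R,5Z)-1-(TBS-oxy)-2,6-dimethyl-8-(Dec)oct-5-en-3-yl methanesulfonate
Conditions: MsCl, Et3N, CH2Cl2, 0 °C
Reagents that add atoms: methanesulfonyl chloride CS(=O)(=O)Cl
Why: Sulfonylation at oxygen (mesylation) keeps the carbinol configuration and installs the leaving group for the inverting displacement.

Step 13
Reactants: 19 (2R,3R,5Z)-1-(TBS-oxy)-2,6-dimethyl-8-(Dec)oct-5-en-3-yl methanesulfonate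
Product: 21 tert-butyl{[(2R,3S,5Z)-3-hydroperoxy-2,6-dimethyl-8-(Dec)oct-5-en-1-yl]oxy}dimethylsilane, via peroxyketal 20 (not isolated)
Conditions: 2-methoxyprop-2-yl hydroperoxide, CsOH·H2O, DMF, 0 to 23 °C; then AcOH/THF/H2O, 23 °C
Reagents that add atoms: 2-methoxyprop-2-yl hydroperoxide COC(C)(C)OO
Why: SN2 displacement of the mesylate by the caesium salt of monoprotected hydrogen peroxide inverts the carbinol carbon (R to S, the later C3 of the dioxane), and mild acid then releases the hydroperoxide from the peroxyketal.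

Step 14
Reactants: 21 tert-butyl{[(2R,3S,5Z)-3-hydroperoxy-2,6-dimethyl-8-(Dec)oct-5-en-1-yl]oxy}dimethylsilane
Product: 23 tert-butyl(dimethyl){(2R)-2-[(3S,6S)-6-methyl-6-(2-Dec-ethyl)-1,2-dioxan-3-yl]propoxy}silane, via organomercurial 22 (not isolated)
Conditions: Hg(OAc)2 (1.1 equiv), CH2Cl2, 0 °C; then NaBH4, aq. NaOH, −20 to 0 °C
Reagents that add atoms: none
Why: Intramolecular peroxymercuration–demercuration, in which Markovnikov anti addition closes the 1,2-dioxane 6-endo at the tertiary olefin carbon through a chair with the C3 substituent equatorial and the Z-disposed chain axial, so that the olefin geometry is translated into the (6S) quaternary centre before NaBH4 replaces mercury by hydrogen.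

Step 15
Reactants: 23 tert-butyl(dimethyl){(2R)-2-[(3S,6S)-6-methyl-6-(2-Dec-ethyl)-1,2-dioxan-3-yl]propoxy}silane
Product: 24 (2S)-2-[(3S,6S)-6-methyl-6-(2-Dec-ethyl)-1,2-dioxan-3-yl]propanoic acid
Conditions: CrO3, H2SO4, acetone/H2O, 0 °C
Reagents that add atoms: water O
Why: Jones oxidation, in which the acidic chromic acid medium cleaves the primary silyl ether and oxidises the alcohol through the aldehyde hydrate to the acid, while the dialkyl peroxide and the α-stereocentre (no base present) should survive.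

Step 16
Reactants: 24 (2S)-2-[(3S,6S)-6-methyl-6-(2-Dec-ethyl)-1,2-dioxan-3-yl]propanoic acid
Product: 25 methyl (2S)-2-[(3S,6S)-6-methyl-6-(2-Dec-ethyl)-1,2-dioxan-3-yl]propanoate (CNP0124238.1)
Conditions: Me3SiCHN2, MeOH/toluene, 0 °C
Reagents that add atoms: trimethylsilyldiazomethane C[Si](C)(C)C=[N+]=[N-]
Why: Esterification with the diazoalkane (protonation, then SN2 of the carboxylate on the methyldiazonium ion) should give the methyl ester under neutral conditions that spare the peroxide.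

**Compound list**

1 | 2,4,4-trimethylcyclohex-2-en-1-one | CC1=CC(C)(C)CCC1=O | starting material
2 | (1S)-2,4,4-trimethylcyclohex-2-en-1-ol | O[C@@H]1C(C)=CC(C)(C)CC1 | intermediate
3 | 1-ethoxy-1-{[(1S)-2,4,4-trimethylcyclohex-2-en-1-yl]oxy}ethene | C=C(OCC)O[C@@H]1C(C)=CC(C)(C)CC1 | intermediate (not isolated)
4 | ethyl 2-[(1R)-2,6,6-trimethylcyclohex-2-en-1-yl]acetate | CCOC(=O)C[C@@H]1C(C)(C)CCC=C1C | intermediate
5 | 2-[(1R)-2,6,6-trimethylcyclohex-2-en-1-yl]acetaldehyde | O=CC[C@@H]1C(C)(C)CCC=C1C | intermediate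
6 | 5-(ethylsulfonyl)-1-phenyl-1H-tetrazole | CCS(=O)(=O)c1nnnn1-c1ccccc1 | starting material
7 | 3-{[tert-butyl(dimethyl)silyl]oxy}propanal | CC(C)(C)[Si](C)(C)OCCC=O | starting material
8 | diethyl {1-[(1-phenyl-1H-tetrazol-5-yl)sulfonyl]ethyl}phosphonate (present as its lithium salt) | CCOP(=O)(OCC)C(C)S(=O)(=O)c1nnnn1-c1ccccc1 | intermediate (not isolated)
9 | 5-{[(2E)-5-{[tert-butyl(dimethyl)silyl]oxy}pent-2-en-2-yl]sulfonyl}-1-phenyl-1H-tetrazole | CC(C)(C)[Si](C)(C)OCC/C=C(\C)S(=O)(=O)c1nnnn1-c1ccccc1 | intermediate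
10 | ring-closed adduct: decalin of 11 with C7 bearing O(H) and C8 bearing methyl and the PT-sulfonyl group (present as the alkoxide; C5, C9, C10 as in 11; both configurations at C7 and C8) | CC(C)(C)[Si](C)(C)OCC[C@@H]1C(C)(S(=O)(=O)c3nnnn3-c3ccccc3)C(O)C[C@@H]2C(C)(C)CCC[C@@]12C | intermediate (not isolated)
11 | tert-butyl(dimethyl){2-[(1R,4aR,8aR)-2,5,5,8a-tetramethyl-1,4,4a,5,6,7,8,8a-octahydronaphthalen-1-yl]ethoxy}silane | CC(C)(C)[Si](C)(C)OCC[C@@H]1C(C)=CC[C@@H]2C(C)(C)CCC[C@@]12C | intermediate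
12 | (1R,4aR,8aR)-1-(2-bromoethyl)-2,5,5,8a-tetramethyl-1,4,4a,5,6,7,8,8a-octahydronaphthalene | BrCC[C@@H]1C(C)=CC[C@@H]2C(C)(C)CCC[C@@]12C | intermediate
13 | methyl (2R)-3-hydroxy-2-methylpropanoate | COC(=O)[C@H](C)CO | starting material
14 | methyl (2R)-3-{[tert-butyl(dimethyl)silyl]oxy}-2-methylpropanoate | COC(=O)[C@H](C)CO[Si](C)(C)C(C)(C)C | intermediate
15 | (2R)-3-{[tert-butyl(dimethyl)silyl]oxy}-2-methylpropanal | CC(C)(C)[Si](C)(C)OC[C@@H](C)C=O | intermediate
16 | (2R,3R)-1-{[tert-butyl(dimethyl)silyl]oxy}-2-methylhex-5-yn-3-ol | CC(C)(C)[Si](C)(C)OC[C@@H](C)[C@H](O)CC#C | intermediate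
17 | (2R,3R)-1-{[tert-butyl(dimethyl)silyl]oxy}-2-methyl-8-[(1R,4aR,8aR)-2,5,5,8a-tetramethyl-1,4,4a,5,6,7,8,8a-octahydronaphthalen-1-yl]oct-5-yn-3-ol | CC(C)(C)[Si](C)(C)OC[C@@H](C)[C@H](O)CC#CCC[C@@H]1C(C)=CC[C@@H]2C(C)(C)CCC[C@@]12C | intermediate
18 | (2R,3R,5Z)-1-{[tert-butyl(dimethyl)silyl]oxy}-2,6-dimethyl-8-[(1R,4aR,8aR)-2,5,5,8a-tetramethyl-1,4,4a,5,6,7,8,8a-octahydronaphthalen-1-yl]oct-5-en-3-ol | CC(C)(C)[Si](C)(C)OC[C@@H](C)[C@H](O)C/C=C(/C)CC[C@@H]1C(C)=CC[C@@H]2C(C)(C)CCC[C@@]12C | intermediate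
19 | (2R,3R,5Z)-1-{[tert-butyl(dimethyl)silyl]oxy}-2,6-dimethyl-8-[(1R,4aR,8aR)-2,5,5,8a-tetramethyl-1,4,4a,5,6,7,8,8a-octahydronaphthalen-1-yl]oct-5-en-3-yl methanesulfonate | CC(C)(C)[Si](C)(C)OC[C@@H](C)[C@H](OS(C)(=O)=O)C/C=C(/C)CC[C@@H]1C(C)=CC[C@@H]2C(C)(C)CCC[C@@]12C | intermediate
20 | tert-butyl{[(2R,3S,5Z)-3-[(2-methoxypropan-2-yl)peroxy]-2,6-dimethyl-8-[(1R,4aR,8aR)-2,5,5,8a-tetramethyl-1,4,4a,5,6,7,8,8a-octahydronaphthalen-1-yl]oct-5-en-1-yl]oxy}dimethylsilane | CC(C)(C)[Si](C)(C)OC[C@@H](C)[C@@H](OOC(C)(C)OC)C/C=C(/C)CC[C@@H]1C(C)=CC[C@@H]2C(C)(C)CCC[C@@]12C | intermediate (not isolated)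
21 | tert-butyl{[(2R,3S,5Z)-3-hydroperoxy-2,6-dimethyl-8-[(1R,4aR,8aR)-2,5,5,8a-tetramethyl-1,4,4a,5,6,7,8,8a-octahydronaphthalen-1-yl]oct-5-en-1-yl]oxy}dimethylsilane | CC(C)(C)[Si](C)(C)OC[C@@H](C)[C@@H](OO)C/C=C(/C)CC[C@@H]1C(C)=CC[C@@H]2C(C)(C)CCC[C@@]12C | intermediate
22 | dioxane 23 carrying an acetoxymercurio group at C5 of the dioxane, equatorial and anti to the C6–O1 bond | CC(C)(C)[Si](C)(C)OC[C@@H](C)[C@@H]1C[C@H]([Hg]OC(C)=O)[C@](C)(CC[C@@H]2C(C)=CC[C@@H]3C(C)(C)CCC[C@@]23C)OO1 | intermediate (not isolated)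
23 | tert-butyl(dimethyl){(2R)-2-[(3S,6S)-6-methyl-6-{2-[(1R,4aR,8aR)-2,5,5,8a-tetramethyl-1,4,4a,5,6,7,8,8a-octahydronaphthalen-1-yl]ethyl}-1,2-dioxan-3-yl]propoxy}silane | CC(C)(C)[Si](C)(C)OC[C@@H](C)[C@@H]1CC[C@](C)(CC[C@@H]2C(C)=CC[C@@H]3C(C)(C)CCC[C@@]23C)OO1 | intermediate
24 | (2S)-2-[(3S,6S)-6-methyl-6-{2-[(1R,4aR,8aR)-2,5,5,8a-tetramethyl-1,4,4a,5,6,7,8,8a-octahydronaphthalen-1-yl]ethyl}-1,2-dioxan-3-yl]propanoic acid | OC(=O)[C@@H](C)[C@@H]1CC[C@](C)(CC[C@@H]2C(C)=CC[C@@H]3C(C)(C)CCC[C@@]23C)OO1 | intermediate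
25 | methyl (2S)-2-[(3S,6S)-6-methyl-6-{2-[(1R,4aR,8aR)-2,5,5,8a-tetramethyl-1,4,4a,5,6,7,8,8a-octahydronaphthalen-1-yl]ethyl}-1,2-dioxan-3-yl]propanoate | COC(=O)[C@@H](C)[C@@H]1CC[C@](C)(CC[C@@H]2C(C)=CC[C@@H]3C(C)(C)CCC[C@@]23C)OO1 | target

**Step count and risks**

Total step count: 16. Longest linear sequence: 12 steps (steps 1, 2, 3, 5, 6, 10, 11, 12, 13, 14, 15, 16).

Step 5 is the most likely to fail. The sulfonyl-stabilised carbanion (or the radical before it) may be quenched by hydrogen transfer before ring B closes, and the facial selectivity at C9 in the Giese step may be low. The fallback uses known chemistry and sets out from 5 and 9. The usual iron-hydride reductive olefin coupling (Fe(acac)3, PhSiH3, EtOH/ethylene glycol, 60 °C) should give the open Giese adduct, seco-sulfone aldehyde F1. A separate intramolecular Julia–Kocienski olefination (KN(SiMe3)2, THF, −78 to 23 °C) should then close ring B and return to 11. This decouples the radical and the polar event and would allow the C9 epimers to be handled at the stage of F1.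

Step 13 is the second risk. E2 elimination of the homoallylic mesylate to a conjugated diene may outrun the slow substitution at the branched secondary carbon. The fallback sets out from 18 and avoids basic substitution:
- desilylation (Bu4NF, THF) to diol F2;
- closure to oxetane F3 (n-BuLi, TsCl, THF; then n-BuLi), with retention at the carbinol carbon;
- opening of the oxetane at its secondary carbon with ethereal H2O2 and Me3SiOTf, with inversion, to hydroperoxy alcohol F4;
- cyclisation under the conditions of step 14 to dioxane alcohol F5;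
- oxidation with CrO3/H2SO4, which comes back to the route at acid 24.

Step 14 is the third risk. During demercuration the β-peroxyalkyl radical may collapse to an epoxide with loss of the O–O bond, and 5-exo attack may compete. The fallback sets out from 21. Cyclisation with PhSeBr (CH2Cl2, −78 °C; anti addition through the same chair) should give selenide F6. Oxidation (H2O2, THF, 0 °C) and syn-elimination of the selenoxide toward C4 should give 3,6-dihydro-1,2-dioxine F7. Diimide (dipotassium azodicarboxylate, AcOH, MeOH) should reduce the ring olefin while sparing the O–O bond and the trisubstituted olefin, and returns to 23.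

Further compounds
F1 | step 5 | Giese adduct of 5 and 9 before ring closure: 2-{2-[5-(TBS-oxy)-2-(PT-sulfonyl)pentan-3-yl]-2,6,6-trimethylcyclohexyl}acetaldehyde (C5 C9 C10 as in 11; sulfonyl carbon unassigned) | CC(C)(C)[Si](C)(C)OCC[C@H](C(C)S(=O)(=O)c1nnnn1-c1ccccc1)[C@]1(C)CCCC(C)(C)[C@H]1CC=O
F2 | step 13 | (2R,3R,5Z)-2,6-dimethyl-8-[(1R,4aR,8aR)-2,5,5,8a-tetramethyl-1,4,4a,5,6,7,8,8a-octahydronaphthalen-1-yl]oct-5-ene-1,3-diol | OC[C@@H](C)[C@H](O)C/C=C(/C)CC[C@@H]1C(C)=CC[C@@H]2C(C)(C)CCC[C@@]12C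
F3 | step 13 | (2R,3R)-3-methyl-2-{(2Z)-3-methyl-5-[(1R,4aR,8aR)-2,5,5,8a-tetramethyl-1,4,4a,5,6,7,8,8a-octahydronaphthalen-1-yl]pent-2-en-1-yl}oxetane | C[C@@H]1CO[C@@H]1C/C=C(/C)CC[C@@H]2C(C)=CC[C@@H]3C(C)(C)CCC[C@@]23C
F4 | step 13 | (2R,3S,5Z)-3-hydroperoxy-2,6-dimethyl-8-[(1R,4aR,8aR)-2,5,5,8a-tetramethyl-1,4,4a,5,6,7,8,8a-octahydronaphthalen-1-yl]oct-5-en-1-ol | OC[C@@H](C)[C@@H](OO)C/C=C(/C)CC[C@@H]1C(C)=CC[C@@H]2C(C)(C)CCC[C@@]12C
F5 | step 13 | (2R)-2-[(3S,6S)-6-methyl-6-{2-[(1R,4aR,8aR)-2,5,5,8a-tetramethyl-1,4,4a,5,6,7,8,8a-octahydronaphthalen-1-yl]ethyl}-1,2-dioxan-3-yl]propan-1-ol | OC[C@@H](C)[C@@H]1CC[C@](C)(CC[C@@H]2C(C)=CC[C@@H]3C(C)(C)CCC[C@@]23C)OO1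
F6 | step 14 | dioxane 23 carrying a phenylselanyl group at C5 of the dioxane (equatorial; anti to the C6–O1 bond) | CC(C)(C)[Si](C)(C)OC[C@@H](C)[C@@H]1C[C@H]([Se]c4ccccc4)[C@](C)(CC[C@@H]2C(C)=CC[C@@H]3C(C)(C)CCC[C@@]23C)OO1
F7 | step 14 | tert-butyl(dimethyl){(2R)-2-[(3S,6S)-6-methyl-6-{2-[(1R,4aR,8aR)-2,5,5,8a-tetramethyl-1,4,4a,5,6,7,8,8a-octahydronaphthalen-1-yl]ethyl}-3,6-dihydro-1,2-dioxin-3-yl]propoxy}silane | CC(C)(C)[Si](C)(C)OC[C@@H](C)[C@@H]1C=C[C@](C)(CC[C@@H]2C(C)=CC[C@@H]3C(C)(C)CCC[C@@]23C)OO1
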